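(The readings are simulated on assumed constants, and the scatter is random.)

In a one-step world, where E simply takes up L, the E lost at constant temperature follows L multiplied by time rather than time itself, so the clock worth reading is an exposure to L.

| setting | Monday's | Sunday's | beta | theta | zeta |
|---|---|---|---|---|---|
| E | 0.050 M | 0.050 M | 0.050 M | 0.050 M | 0.050 M |
| L | 0.090 M | 0.18 M | 0.100 M | 0.150 M | 0.200 M |
| remark | run made earlier | run made earlier |  |  |  |
| time |  |  | 40 h | 40 h | 40 h |

Monday's run (percent of the E charged)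

| time / h | Q / % | D / % |
|---|---|---|
| 1.00 | 0.7 | 3.3 |
| 3.00 | 0 | 6.1 |
| 6.00 | 1.2 | 10.9 |
| 8.00 | 2.4 | 12.3 |
| 12.0 | 2.5 | 16.4 |
| 15.0 | 4.7 | 19.0 |
| 20.0 | 7.1 | 21.6 |

Sunday's run (percent of the E charged)

| time / h | Q / % | D / % |
|---|---|---|
| 1.50 | 0 | 5.9 |
| 2.50 | 0 | 9.3 |
| 4.00 | 1.9 | 10.7 |
| 6.00 | 4.0 | 19.0 |
| 8.00 | 5.0 | 20.9 |
| 12.0 | 10.7 | 24.1 |
| 20.0 | 22.1 | 25.1 |

* final Q, as a percentage of the E charged, for each flask in turn (beta, theta, zeta)

- a reading or a percentage of D counts all its forms, free or not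

1. First instants. At 1.50 h Sunday's run reads 5.9% of D and 0% of Q, so D comes before Q. Reading D plus Q as E lost, Sunday's flask, with twice Monday's L, has lost 1.76 times Monday's amount at 8.00 h; the loss rises with L, a pseudo-first-order pattern.

2. Middle. Sunday's D reads 24.1% at 12.0 h and 25.1% at 20.0 h, a rise of 1 percentage point against a scatter of 1 point in each reading, while Q reads 10.7% and then 22.1%. Counting one L per D and two per Q, the readings of Sunday's flask put the L spent at 0.0347 M, which gives it about 195 M·min of exposure, the mean free L multiplied by the hours. Its Q per exposure, as a fraction of the E charged, is 1.89 × 10⁻⁵ L mol⁻¹ s⁻¹, a rough chord through the origin, since Q starts with a lag.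

3. End. If L is spent at Sunday's pace per exposure, the charge times the time is divided by 1.21. My own reckoning therefore gives exposures of 198 M·min for beta, 297 M·min for theta and 396 M·min for zeta, and so Q of 22.4%, 33.6% and 44.8%.

4. The forecast gives 20%, 35% and 48%, after a slowing that “nudges these down a little”.

5. The flasks give 19.8%, 32.7% and 44.0%.

    E + L ⇌ J + D (K = 0.740, k = 6.70 × 10⁻⁵ L mol⁻¹ s⁻¹)
    D + L ⇌ J + Q (K = 1.50, k = 1.30 × 10⁻⁴ L mol⁻¹ s⁻¹)
    E + D ⇌ X, settled at all times (K = 6.50 L mol⁻¹)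
    D ⇌ Z (K = 0.900, k = 2.30 × 10⁻⁶ s⁻¹)

Taking mean L from the charge and the L left, beta's exposure at 40.0 h is 199 M·min and zeta's is 411 M·min, so Q per exposure is 1.66 × 10⁻⁵ L mol⁻¹ s⁻¹ in beta and 1.78 × 10⁻⁵ L mol⁻¹ s⁻¹ in zeta, each lower than the 1.89 × 10⁻⁵ L mol⁻¹ s⁻¹ read off Sunday's run at 20.0 h. In beta at 40.0 h, free D goes on to Q 3.7 times as fast as it goes to Z, counting the forward rates alone, and Z stands at 4.53%.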